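**Retrosynthetic overview**
1. Locants follow flavonoid numbering: U is the upper 3-deoxyflavan (rings A, C, B) and L is the lower flavan-3,4-diol (rings D, F, E). The plan rests on ring A, where O1-U on C8a-U and a hydroxyl on the adjacent C8-U sit between the C7-U oxygen and the C4a-U side chain. This is the pattern left when an oxygen nucleophile and an electrophile add across a C8-U/C8a-U aryne.
2. Key disconnection: the O1-U–C8a-U and C8-U–O bonds are made in one flask from a (1S,3R)-1,3-diarylpropanol whose proto-ring A is 3-fluoro-4-benzyloxyphenyl. The sequence is aryne formation, closure of ring C by the C2-U alkoxide, then borylation and oxidation of the C8-U anion under amine-free conditions.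
3. The propanol comes from gallacetophenone (ring D; acetyl masked as a ketal, O8a-L as a MOM ether). The steps are formylation at C6-L, Claisen–Schmidt condensation, rhodium-catalysed asymmetric 1,4-arylation (sets C4-U) and CBS reduction (sets C2-U).
4. Ring F: the acetyl group is unmasked and taken through a chalcone and a Juliá–Colonna epoxide to the 2,3-trans dihydroflavonol, which fixes C2-L. A flat flavonol would offer no face control so far from the upper unit. C3-L and C4-L are therefore set from C2-L, by kinetic protonation of the C3-L/C4-L enol silyl ether and then hydride reduction, both anti to ring E, to give the all-cis array.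
5. Ring order: C (step 9), then F (step 14). Rings A, B, D and E are bought, and hydrogenolysis comes last.

Key step: step 9

Abbreviation: ArD = 2,3-bis(benzyloxy)-4-(methoxymethoxy)-5-(2-methyl-1,3-dioxolan-2-yl)phenyl. It is attached through C6-L and carries benzyloxy on C7-L and C8-L, MOM-oxy on C8a-L and the ketal on C4a-L.
Assumption: the facial sense of (S)-BINAP (step 7) and of poly-L-leucine (step 13) is carried over from simple E-enones and from chalcone itself. If a test run shows the opposite sense, the antipodal ligand or polymer is used and nothing else changes.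

**Step 1**
Reactants: 1 gallacetophenone
Product: 2 3',4'-bis(benzyloxy)-2'-hydroxyacetophenone
Conditions: BnBr (2.1 equiv), K2CO3 (2.2 equiv), DMF, rt
Reagents that add atoms: benzyl bromide, BrCc1ccccc1
Why: Williamson ether synthesis; the 2'-hydroxyl is locked in a hydrogen bond to the acetyl oxygen and should stay free when only two equivalents of halide are offered.

**Step 2**
Reactants: 2 3',4'-bis(benzyloxy)-2'-hydroxyacetophenone
Product: 3 3',4'-bis(benzyloxy)-5'-bromo-2'-hydroxyacetophenone
Conditions: NBS (1.0 equiv), MeCN, 0 °C → rt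
Reagents that add atoms: N-bromosuccinimide, O=C1CCC(=O)N1Br
Why: Electrophilic aromatic bromination; the free 2'-hydroxyl directs para to C5', which is also ortho to the 4'-ether and is the only activated open position, so the halogen lands on the future C6-L.

**Step 3**
Reactants: 3 3',4'-bis(benzyloxy)-5'-bromo-2'-hydroxyacetophenone
Product: 4 3',4'-bis(benzyloxy)-5'-bromo-2'-(methoxymethoxy)acetophenone
Conditions: NaH (1.1 equiv), DMF, 0 °C; MOMCl (1.2 equiv)
Reagents that add atoms: chloromethyl methyl ether, COCCl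
Why: O-alkylation of the sodium phenoxide (Williamson type); the MOM ether withstands every basic and organometallic step up to step 13 and is the one group on ring D that mild acid can later remove beside benzyl ethers.

**Step 4**
Reactants: 4 3',4'-bis(benzyloxy)-5'-bromo-2'-(methoxymethoxy)acetophenone
Product: 5 2-[3,4-bis(benzyloxy)-5-bromo-2-(methoxymethoxy)phenyl]-2-methyl-1,3-dioxolane
Conditions: (TMSOCH2)2 (2 equiv), TMSOTf (5 mol %), CH2Cl2, −78 → −20 °C; pyridine
Reagents that add atoms: 1,2-bis(trimethylsilyloxy)ethane, C[Si](C)(C)OCCO[Si](C)(C)C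
Why: Noyori ketalisation under aprotic TMSOTf catalysis, driven by disiloxane formation, masks the acetyl group against organolithiums, enolisation and borane at a temperature at which the MOM ether is not touched.

**Step 5**
Reactants: 5 2-[3,4-bis(benzyloxy)-5-bromo-2-(methoxymethoxy)phenyl]-2-methyl-1,3-dioxolane
Product: 7 ring D aldehyde ArD–CHO, via aryllithium 6 (not isolated)
Conditions: n-BuLi (1.05 equiv), THF, −78 °C; DMF (3 equiv), −78 → 0 °C; H2O
Reagents that add atoms: N,N-dimethylformamide, CN(C)C=O (n-butyllithium, [Li]CCCC, supplies the lithium of 6 only)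
Why: Bromine–lithium exchange followed by Bouveault formylation; exchange at −78 °C is faster than any attack on the benzyl, MOM or ketal groups.

**Step 6**
Reactants: 7 ring D aldehyde ArD–CHO; 8 4'-benzyloxyacetophenone
Product: 9 (E)-1-[4-(benzyloxy)phenyl]-3-ArD-prop-2-en-1-one (upper chalcone)
Conditions: KOH, EtOH/THF, rt
Reagents that add atoms: none
Why: Claisen–Schmidt condensation (aldol addition, then E1cB dehydration) of a non-enolisable aldehyde with a methyl ketone gives the E-enone, and the only other acetyl group is hidden as its ketal.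

**Step 7**
Reactants: 9 upper chalcone; 10 4-benzyloxy-3-fluorophenylboronic acid
Product: 11 (3R)-1-[4-(benzyloxy)phenyl]-3-[4-(benzyloxy)-3-fluorophenyl]-3-ArD-propan-1-one
Conditions: [RhCl(C2H4)2]2 (2.5 mol %), (S)-BINAP (5.5 mol %), KOH (0.5 equiv), dioxane/H2O 10:1, 50 °C; 10 (2.5 equiv)
Reagents that add atoms: none
Why: Hayashi–Miyaura reaction; the aryl-rhodium species adds 1,4 to the E-enone, the (S)-BINAP quadrants select the enone face that gives (R) at C4-U, and the boronic acid has no ortho substituent, so transmetalation and insertion are unhindered.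

**Step 8**
Reactants: 11 (3R)-β,β-diaryl ketone
Product: 12 (1S,3R)-1-[4-(benzyloxy)phenyl]-3-[4-(benzyloxy)-3-fluorophenyl]-3-ArD-propan-1-ol (key-step precursor)
Conditions: (R)-Me-CBS (0.2 equiv), BH3·SMe2 (1.2 equiv), THF, −20 °C; MeOH
Reagents that add atoms: none
Why: Corey–Bakshi–Shibata reduction; the (R)-oxazaborolidine treats the aryl group as the large substituent and delivers hydride to the face that gives the (S)-carbinol at C2-U under reagent control, independently of the remote C4-U centre.

**Step 9**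
Reactants: 12 (1S,3R)-1,3-diarylpropanol
Product: 17 (2S,4R)-2,4-trans 7-benzyloxy-2-(4-benzyloxyphenyl)-4-ArD-chroman-8-ol, via dilithio species 13 (not isolated), via aryne alkoxide 14 (not isolated), via C8-U aryllithium 15 (not isolated), via dimethyl boronate 16 (not isolated)
Conditions: n-BuLi (1.0 equiv), THF, −78 °C; lithium 2,2,6,6-tetramethylpiperidide (LiTMP, 1.3 equiv), −78 °C, then n-BuLi (1.0 equiv); −78 → −20 °C; B(OMe)3 (5 equiv), −78 °C → rt; 30% H2O2, 0 °C
Reagents that add atoms: hydrogen peroxide, OO (n-butyllithium, [Li]CCCC, supplies the lithium of 13–15 and trimethyl borate, COB(OC)OC, the boron group of 16 only)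
Why: Proposed new method: after O-lithiation, LiTMP removes H8a-U, the only hydrogen next to fluorine, and the n-BuLi added afterwards turns the liberated amine back into LiTMP, so the metalation is driven to completion and no N–H acid remains; on warming, LiF leaves and the C8-U/C8a-U aryne 14 forms. The tethered C2-U alkoxide adds to C8a-U in a 6-exo-dig closure of ring C (O1-U–C8a-U bond) and leaves the carbanion on C8-U, which B(OMe)3 captures and H2O2 converts into the C8-U–O bond. The closest known reactions are the cyclisation of tethered alkoxides onto arynes to give chromans and the three-component aryne couplings in which a carbon or nitrogen nucleophile adds and an electrophile quenches the aryl anion; borate capture after an oxygen nucleophile is the extension. The step needs oxygen at C8a-U and charge at C8-U: the C7-U benzyloxy group next to the triple bond makes the remote carbon C8a-U the electrophilic end, as in 3-alkoxyarynes, and the three-carbon tether can reach only that carbon. Aryllithium 15 sits between two oxygens like 2-lithioresorcinol dibenzyl ether, which is routinely handled at 0 °C, so it should outlast the warming period. No stereocentre is formed, and because the new ether bond is made at the aryl carbon, the C2-U and C4-U configurations of 12 pass unchanged into the 2,4-trans flavan.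

**Step 10**
Reactants: 17 8-hydroxyflavan
Product: 18 (2S,4R)-7,8-bis(benzyloxy)-2-(4-benzyloxyphenyl)-4-ArD-chroman
Conditions: BnBr (1.3 equiv), K2CO3 (1.5 equiv), DMF, rt
Reagents that add atoms: benzyl bromide, BrCc1ccccc1
Why: Williamson ether synthesis on the only free phenol, which levels all ring A and ring B oxygens to benzyl ethers for the single final hydrogenolysis.

**Step 11**
Reactants: 18 ketal-protected flavan
Product: 19 methyl ketone (acetyl on C4a-L free; MOM ether on O8a-L kept)
Conditions: PPTS (0.2 equiv), acetone/H2O 10:1, 40 °C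
Reagents that add atoms: water, O
Why: Acid-catalysed ketal hydrolysis; the dioxolane ionises to an oxocarbenium ion stabilised by the alkoxy-rich ring D far faster than the aryl MOM ether is cleaved, so buffered acid should free only the acetyl group.

**Step 12**
Reactants: 19 methyl ketone; 20 4-benzyloxybenzaldehyde
Product: 21 lower (E)-chalcone with 2'-O-MOM
Conditions: KOH, EtOH/THF, rt
Reagents that add atoms: none
Why: Claisen–Schmidt condensation of the only enolisable ketone with a non-enolisable aldehyde gives the E-enone, and H4-U is far too weakly acidic for hydroxide to epimerise the upper unit.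

**Step 13**
Reactants: 21 lower chalcone
Product: 22 (αR,βS)-trans-epoxychalcone
Conditions: poly-L-leucine, urea·H2O2 (1.5 equiv), DBU (1.5 equiv), THF, rt
Reagents that add atoms: urea–hydrogen peroxide, NC(N)=O.OO
Why: Juliá–Colonna epoxidation (Weitz–Scheffer addition of hydroperoxide inside the helical polypeptide); poly-L-leucine should give the (αR,βS)-trans epoxide under catalyst control, and the MOM ether keeps the 2'-oxygen out of an Algar–Flynn–Oyamada pathway.

**Step 14**
Reactants: 22 (αR,βS)-epoxychalcone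
Product: 24 (2R,3R)-2,3-trans dihydroflavonol of the lower unit (ring F closed), via free 2'-phenol epoxide 23 (not isolated)
Conditions: HCl (1.25 M in MeOH), THF, 45 °C
Reagents that add atoms: none
Why: Acidic acetal cleavage frees O8a-L, which opens the epoxide at the benzylic carbon in a 6-endo-tet closure of ring F with inversion, so Cα becomes (3R) unchanged and Cβ becomes (2R) in the thermodynamically preferred 2,3-trans dihydroflavonol.

**Step 15**
Reactants: 24 (2R,3R)-dihydroflavonol
Product: 25 (2R)-3,4-bis(tert-butyldimethylsilyloxy)flav-3-ene of the lower unit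
Conditions: TBSOTf (3 equiv), Et3N (5 equiv), CH2Cl2, 0 °C → rt
Reagents that add atoms: tert-butyldimethylsilyl trifluoromethanesulfonate, CC(C)(C)[Si](C)(C)OS(=O)(=O)C(F)(F)F
Why: The same silyl triflate and amine silylate the C3-L hydroxyl and enolise the C4-L ketone softly; no free enolate forms, so ring F cannot open by E1cB loss of O1-L, and C2-L is kept while C3-L becomes planar.

**Step 16**
Reactants: 25 bis-silyl enediol ether
Product: 26 (2R,3S)-2,3-cis 3-O-TBS dihydroflavonol of the lower unit
Conditions: CSA (0.2 equiv), CH2Cl2/MeOH 10:1, −40 °C; cold aq NaHCO3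
Reagents that add atoms: none
Why: Diastereoselective kinetic C-protonation of a cyclic silyl enol ether; allylic 1,2-strain with the C3-L silyloxy group forces ring E pseudo-axial at C2-L, so the proton enters C3-L from the opposite face and gives the less stable 2,3-cis ketone, whose equatorial H3 lies near the carbonyl plane and should enolise only slowly.

**Step 17**
Reactants: 26 2,3-cis ketone
Product: 27 (2R,3R,4R)-all-cis 3-O-TBS flavan-3,4-diol of the lower unit
Conditions: NaBH4, CeCl3·7H2O, MeOH/THF, −78 → −40 °C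
Reagents that add atoms: none
Why: Luche-type hydride reduction; axial attack on the face opposite the axial C3-L silyloxy group and ring E (polar Felkin–Anh and steric control agree) should give the equatorial 4-hydroxyl cis to both neighbours, (4R), in a medium too weakly basic to epimerise C3-L.

**Step 18**
Reactants: 27 3-O-TBS diol
Product: 28 hexa-O-benzyl ether of the target
Conditions: TBAF (1.5 equiv), AcOH (1.5 equiv), THF, 0 °C → rt
Reagents that add atoms: none
Why: Fluoride-induced desilylation buffered by acetic acid, which avoids both acid ionisation of the benzylic C4-L hydroxyl and strongly basic alkoxides.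

**Step 19**
Reactants: 28 hexa-O-benzyl ether
Product: 29 CNP0209379.1
Conditions: H2 (1 atm), Pd(OH)2/C, THF/MeOH, rt
Reagents that add atoms: none
Why: Catalytic hydrogenolysis of the six benzyl aryl ethers in neutral solvent; the primary benzyl–oxygen bonds are cleaved much faster than the hindered secondary benzylic C2–O1 and C4-L–OH bonds, and no stereocentre is touched.

**Compound list**
1 | gallacetophenone | CC(=O)c1ccc(O)c(O)c1O | starting material
2 | 3',4'-bis(benzyloxy)-2'-hydroxyacetophenone | CC(=O)c1ccc(OCc2ccccc2)c(OCc2ccccc2)c1O | intermediate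
3 | 3',4'-bis(benzyloxy)-5'-bromo-2'-hydroxyacetophenone | CC(=O)c1cc(Br)c(OCc2ccccc2)c(OCc2ccccc2)c1O | intermediate
4 | 3',4'-bis(benzyloxy)-5'-bromo-2'-(methoxymethoxy)acetophenone | CC(=O)c1cc(Br)c(OCc2ccccc2)c(OCc2ccccc2)c1OCOC | intermediate
5 | 2-[3,4-bis(benzyloxy)-5-bromo-2-(methoxymethoxy)phenyl]-2-methyl-1,3-dioxolane | CC1(OCCO1)c1cc(Br)c(OCc2ccccc2)c(OCc2ccccc2)c1OCOC | intermediate
6 | ArD–Li, aryllithium at C6-L | CC1(OCCO1)c1cc([Li])c(OCc2ccccc2)c(OCc2ccccc2)c1OCOC | intermediate
7 | 2,3-bis(benzyloxy)-4-(methoxymethoxy)-5-(2-methyl-1,3-dioxolan-2-yl)benzaldehyde (ArD–CHO) | CC1(OCCO1)c1cc(C=O)c(OCc2ccccc2)c(OCc2ccccc2)c1OCOC | intermediate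
8 | 4'-benzyloxyacetophenone | CC(=O)c1ccc(OCc2ccccc2)cc1 | starting material
9 | (E)-1-[4-(benzyloxy)phenyl]-3-ArD-prop-2-en-1-one | O(Cc5ccccc5)c1ccc(C(=O)/C=C/c3cc(C6(C)OCCO6)c(OCOC)c(OCc5ccccc5)c3OCc5ccccc5)cc1 | intermediate
10 | 4-benzyloxy-3-fluorophenylboronic acid | OB(O)c1ccc(OCc2ccccc2)c(F)c1 | starting material
11 | (3R)-1-[4-(benzyloxy)phenyl]-3-[4-(benzyloxy)-3-fluorophenyl]-3-ArD-propan-1-one | O(Cc5ccccc5)c1ccc(C(=O)C[C@@H](c3cc(C6(C)OCCO6)c(OCOC)c(OCc5ccccc5)c3OCc5ccccc5)c3ccc(OCc5ccccc5)c(F)c3)cc1 | intermediate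
12 | (1S,3R)-1-[4-(benzyloxy)phenyl]-3-[4-(benzyloxy)-3-fluorophenyl]-3-ArD-propan-1-ol | O(Cc5ccccc5)c1ccc([C@@H](O)C[C@@H](c3cc(C6(C)OCCO6)c(OCOC)c(OCc5ccccc5)c3OCc5ccccc5)c3ccc(OCc5ccccc5)c(F)c3)cc1 | intermediate
13 | lithium alkoxide of 12 lithiated at C8a-U | O(Cc5ccccc5)c1ccc([C@@H](O[Li])C[C@@H](c3cc(C6(C)OCCO6)c(OCOC)c(OCc5ccccc5)c3OCc5ccccc5)c3ccc(OCc5ccccc5)c(F)c3[Li])cc1 | intermediate
14 | C8-U/C8a-U aryne bearing the C2-U lithium alkoxide | O(Cc5ccccc5)c1ccc([C@@H](O[Li])C[C@@H](c3cc(C6(C)OCCO6)c(OCOC)c(OCc5ccccc5)c3OCc5ccccc5)C3=CC=C(OCc5ccccc5)C#C3)cc1 | intermediate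
15 | (2S,4R)-8-lithio-7-benzyloxy-2-(4-benzyloxyphenyl)-4-ArD-chroman | O(Cc5ccccc5)c1ccc([C@@H]2C[C@@H](c3cc(C6(C)OCCO6)c(OCOC)c(OCc5ccccc5)c3OCc5ccccc5)c3ccc(OCc5ccccc5)c([Li])c3O2)cc1 | intermediate
16 | dimethyl boronate at C8-U of the same flavan | O(Cc5ccccc5)c1ccc([C@@H]2C[C@@H](c3cc(C6(C)OCCO6)c(OCOC)c(OCc5ccccc5)c3OCc5ccccc5)c3ccc(OCc5ccccc5)c(B(OC)OC)c3O2)cc1 | intermediate
17 | (2S,4R)-7-benzyloxy-2-(4-benzyloxyphenyl)-4-ArD-chroman-8-ol (2,4-trans) | O(Cc5ccccc5)c1ccc([C@@H]2C[C@@H](c3cc(C6(C)OCCO6)c(OCOC)c(OCc5ccccc5)c3OCc5ccccc5)c3ccc(OCc5ccccc5)c(O)c3O2)cc1 | intermediate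
18 | (2S,4R)-7,8-bis(benzyloxy)-2-(4-benzyloxyphenyl)-4-ArD-chroman | O(Cc5ccccc5)c1ccc([C@@H]2C[C@@H](c3cc(C6(C)OCCO6)c(OCOC)c(OCc5ccccc5)c3OCc5ccccc5)c3ccc(OCc5ccccc5)c(OCc5ccccc5)c3O2)cc1 | intermediate
19 | as 18 with acetyl in place of the ketal on C4a-L | O(Cc5ccccc5)c1ccc([C@@H]2C[C@@H](c3cc(C(C)=O)c(OCOC)c(OCc5ccccc5)c3OCc5ccccc5)c3ccc(OCc5ccccc5)c(OCc5ccccc5)c3O2)cc1 | intermediate
20 | 4-benzyloxybenzaldehyde | O=Cc1ccc(OCc2ccccc2)cc1 | starting material
21 | lower (E)-chalcone, 2'-O-MOM, upper unit (2S,4R) | O(Cc5ccccc5)c1ccc([C@@H]2C[C@@H](c3cc(C(=O)/C=C/c6ccc(OCc5ccccc5)cc6)c(OCOC)c(OCc5ccccc5)c3OCc5ccccc5)c3ccc(OCc5ccccc5)c(OCc5ccccc5)c3O2)cc1 | intermediate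
22 | (αR,βS)-trans-epoxide of 21 | O(Cc5ccccc5)c1ccc([C@@H]2C[C@@H](c3cc(C(=O)[C@@H]6O[C@H]6c7ccc(OCc5ccccc5)cc7)c(OCOC)c(OCc5ccccc5)c3OCc5ccccc5)c3ccc(OCc5ccccc5)c(OCc5ccccc5)c3O2)cc1 | intermediate
23 | epoxide 22 with free O8a-L phenol | O(Cc5ccccc5)c1ccc([C@@H]2C[C@@H](c3cc(C(=O)[C@@H]6O[C@H]6c7ccc(OCc5ccccc5)cc7)c(O)c(OCc5ccccc5)c3OCc5ccccc5)c3ccc(OCc5ccccc5)c(OCc5ccccc5)c3O2)cc1 | intermediate
24 | hexa-O-benzyl (2R,3R)-2,3-trans dihydroflavonol (lower) on the (2S,4R) upper flavan | O(Cc5ccccc5)c1ccc([C@@H]2C[C@@H](c3cc4c(c(OCc5ccccc5)c3OCc5ccccc5)O[C@H](c3ccc(OCc5ccccc5)cc3)[C@@H](O)C4=O)c3ccc(OCc5ccccc5)c(OCc5ccccc5)c3O2)cc1 | intermediate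
25 | (2R)-3,4-bis(TBS-oxy)flav-3-ene (lower) | O(Cc5ccccc5)c1ccc([C@@H]2C[C@@H](c3cc4c(c(OCc5ccccc5)c3OCc5ccccc5)O[C@H](c3ccc(OCc5ccccc5)cc3)C(O[Si](C)(C)C(C)(C)C)=C4O[Si](C)(C)C(C)(C)C)c3ccc(OCc5ccccc5)c(OCc5ccccc5)c3O2)cc1 | intermediate
26 | (2R,3S)-2,3-cis 3-O-TBS dihydroflavonol (lower) | O(Cc5ccccc5)c1ccc([C@@H]2C[C@@H](c3cc4c(c(OCc5ccccc5)c3OCc5ccccc5)O[C@H](c3ccc(OCc5ccccc5)cc3)[C@H](O[Si](C)(C)C(C)(C)C)C4=O)c3ccc(OCc5ccccc5)c(OCc5ccccc5)c3O2)cc1 | intermediate
27 | (2R,3R,4R)-all-cis 3-O-TBS flavan-3,4-diol (lower) | O(Cc5ccccc5)c1ccc([C@@H]2C[C@@H](c3cc4c(c(OCc5ccccc5)c3OCc5ccccc5)O[C@H](c3ccc(OCc5ccccc5)cc3)[C@H](O[Si](C)(C)C(C)(C)C)[C@@H]4O)c3ccc(OCc5ccccc5)c(OCc5ccccc5)c3O2)cc1 | intermediate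
28 | hexa-O-benzyl ether of the target, lower (2R,3R,4R), upper (2S,4R) | O(Cc5ccccc5)c1ccc([C@@H]2C[C@@H](c3cc4c(c(OCc5ccccc5)c3OCc5ccccc5)O[C@H](c3ccc(OCc5ccccc5)cc3)[C@H](O)[C@@H]4O)c3ccc(OCc5ccccc5)c(OCc5ccccc5)c3O2)cc1 | intermediate
29 | CNP0209379.1: upper (2S,4S) 2,4-trans, lower (2R,3R,4R) all-cis (the C4-U descriptor changes from R to S only because the ligand ranking changes on debenzylation) | Oc1ccc([C@@H]2C[C@@H](c3cc4c(c(O)c3O)O[C@H](c3ccc(O)cc3)[C@H](O)[C@@H]4O)c3ccc(O)c(O)c3O2)cc1 | target

**Totals**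
Total step count: 19. Longest linear sequence: 19 steps (1 → 29). Compounds 8, 10 and 20 are bought and enter directly.

**Steps most likely to fail**

Step 9 (Proposed new method). The C8-U aryllithium may be protonated before the borate arrives, by residual amine, by a benzylic ether CH2 or by H4-U. The hindered metalation next to fluorine may also stay incomplete. Fallback: from 12 the closure is run as a plain aryne etherification, using n-BuLi (1 equiv), then lithium 2,2,6,6-tetramethylpiperidide (2.5 equiv), THF, −78 → 0 °C and an aqueous quench. This should give the 8-unsubstituted 2,4-trans flavan F1. The C8-U oxygen is then introduced by a separate cooperative directed ortho-metalation between O1-U and the C7-U ether (n-BuLi, TMEDA, THF, 0 °C, as used for resorcinol dibenzyl ether), followed by B(OMe)3 and H2O2. The fallback rejoins the route at 17.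

Step 16. The face selectivity of the protonation may be poor, or the 2,3-cis ketone may epimerise back to the trans isomer before it is reduced. Fallback: from 21, HCl in MeOH/THF removes the MOM group to give the 2'-hydroxychalcone F2. Algar–Flynn–Oyamada oxidation (H2O2, NaOH, MeOH/THF) then gives the flavonol F3. Hydrogenation under pressure over Raney Ni adds all ring F hydrogens from one face of the pyranone and cleaves the benzyl ethers. Neither face is preferred, so 29 should form together with its lower-unit (2S,3S,4S) diastereomer F4, and the two are separated by preparative reversed-phase HPLC. The fallback rejoins the route at 29.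

Step 14. The p-alkoxybenzylic epoxide may open solvolytically, or the aroyl group may migrate, before the phenol is free, with loss of stereochemical fidelity at C2-L. Fallback: from 22, phenylmethanethiol and SnCl4 (CH2Cl2, −20 °C) open the epoxide at Cβ and strip the MOM group. This gives the 2'-hydroxy-α-hydroxy-β-(benzylsulfanyl)dihydrochalcone F5, in which Cα is untouched and both Cβ epimers are present. AgBF4 (CH2Cl2, 0 °C) then activates sulfur, and O8a-L closes ring F under control by the C3-L centre. The fallback rejoins the route at 24.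

**Further compounds**
F1 | step 9 | (2S,4R)-7-benzyloxy-2-(4-benzyloxyphenyl)-4-ArD-chroman (H on C8-U) | O(Cc5ccccc5)c1ccc([C@@H]2C[C@@H](c3cc(C6(C)OCCO6)c(OCOC)c(OCc5ccccc5)c3OCc5ccccc5)c3ccc(OCc5ccccc5)cc3O2)cc1
F2 | step 16 | lower (E)-2'-hydroxychalcone | O(Cc5ccccc5)c1ccc([C@@H]2C[C@@H](c3cc(C(=O)/C=C/c6ccc(OCc5ccccc5)cc6)c(O)c(OCc5ccccc5)c3OCc5ccccc5)c3ccc(OCc5ccccc5)c(OCc5ccccc5)c3O2)cc1
F3 | step 16 | hexa-O-benzyl flavonol (lower unit) | O(Cc5ccccc5)c1ccc([C@@H]2C[C@@H](c3cc4c(c(OCc5ccccc5)c3OCc5ccccc5)oc(-c3ccc(OCc5ccccc5)cc3)c(O)c4=O)c3ccc(OCc5ccccc5)c(OCc5ccccc5)c3O2)cc1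
F4 | step 16 | diastereomer of 29 with lower unit (2S,3S,4S) | Oc1ccc([C@@H]2C[C@@H](c3cc4c(c(O)c3O)O[C@@H](c3ccc(O)cc3)[C@@H](O)[C@H]4O)c3ccc(O)c(O)c3O2)cc1
F5 | step 14 | 2'-hydroxy-α-hydroxy-β-(benzylsulfanyl)dihydrochalcone, Cα as in 22, both Cβ epimers | O(Cc5ccccc5)c1ccc([C@@H]2C[C@@H](c3cc(C(=O)[C@H](O)C(SCc5ccccc5)c6ccc(OCc5ccccc5)cc6)c(O)c(OCc5ccccc5)c3OCc5ccccc5)c3ccc(OCc5ccccc5)c(OCc5ccccc5)c3O2)cc1
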